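In a one-step world D and G simply meet until the smaller charge is gone, but here G has two more ways out.

D 1.5 M; G 1.58 M; time 20 h

    D + G → L + E (k1 = 3.4 × 10⁻⁵ /M/s)
    G ⇌ Z (K2 = 15, k2 = 3.1 × 10⁻⁶ /s)
    2 G → G2 (k3 = 5.2 × 10⁻⁵ /M/s)

- which holds at 20 h: what has brought the reaction to rest, or that it has not come to rest (all of D has reacted / it is still moving / forward and back rates have come level)
- L at 20 h, in percent of the D charged

- two of one species on the left: rate k times its square, two consumed each time
- the reaction counts as stopped when no species that holds the D changes by six tenths of a point or more over the second half of the time
- run time (flask): 20 h

We turn the constants into times at the charged amounts. G lasts about 5.45 h against D and 1.69 h against itself. Its passage to Z takes 89.6 h, far longer than either, so we drop Z and keep two times. Their ratio is 3.22, so at the start G loses itself faster than it finds D.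

That ratio shifts as [G] and [D] fall, so we carry its constant part: the G lost to itself for each G lost to D at equal [G] and [D], which is twice k3 over k1. This is the waste factor, a selectivity factor, 3.06.

Dividing the two rates removes time. Take m, the charge of D over the factor less one, 0.729 M. The fraction of D left when [G] reaches nothing is m/(m + charge of G), raised to one over the factor less one: 57.1%. So, with Z left out, our reckoning puts the stall of L near 42.9%. Once [G] is well below [D], D consumes G over about 9.54 h, half the run, so we expect L a little under that figure and still moving.

The forecast gives 40% and "it is still moving": “G is lost mainly to its own dimerisation”.

The flask gives 40.1% of L at 20 h, and it is still moving, the largest change of a share over the second half being 3.7 percentage points. At that time the G spent on itself, twice G2, is 0.910 M, more than the 0.601 M spent on D as E, and G, the limiting reagent, stands at 1.4% of its charge. Ten times as long, this flask shows 41.7%, and left far longer still 44.6%, past our figure. For the neighbour flask with 2.5 M of D, the same factor, Z again left out, puts the stall at 33.3%, and that flask shows 32.3% at 20.0 h.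

(The constants used here were set for the occasion; the flask was simulated.)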